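Readings and results were computed for an exercise, and the scatter is random.

If two substrates draw on one partner through one catalyst, the first thing to ask is how the partner is divided between them.

| flask | starting material | partner | second substrate | catalyst | remark | time |
|---|---|---|---|---|---|---|
| Thursday's | 0.37 M | 0.444 M | 0.50 M | 0.74 mM | run made earlier |  |
| Wednesday's | 0.18 M | 0.444 M | 0.74 M | 0.74 mM | run made earlier |  |
| winter | 0.37 M | 0.444 M | 0.740 M | 0.74 mM |  | 12 h |
| summer | 0.37 M | 0.444 M | 0.740 M | 1.5 mM |  | 12 h |

- Thursday's (time / h: starting material / %, target / %, over-reaction product / %): 0.200: 38.8, 57.0, 2.4; 0.417: 29.7, 61.9, 11.1; 1.00: 20.4, 51.1, 25.8; 2.50: 20.6, 28.3, 53.9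
- Wednesday's (time / h: starting material / %, target / %, over-reaction product / %): 0.200: 33.1, 64.1, 4.1; 0.417: 19.7, 68.6, 9.2; 1.00: 11.9, 56.6, 29.7; 2.50: 10.0, 29.3, 60.7

(each reading ± 1 percentage point)

* which of these there is most of at the end, counted by the starting material in it, winter (target / over-reaction product / starting material)
* which of these there is most of at the end, counted by the starting material in it, summer (target / over-reaction product / starting material)
* how much there is at the end of the one of these that leads, in percent of the starting material charged: winter
* how much there is at the end of the one of these that leads, in percent of the starting material charged: summer

- no earlier run changes the charge of catalyst; that part of a forecast is a guess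

Why does the starting material stop? On Thursday it reads 20.4% at 1.00 h and 20.6% at 2.50 h, while the target keeps turning into over-reaction product. I take this stop as the point where [partner], the limiting reagent, reaches zero. Each share is then a subtraction: Thursday's starting material took 0.294 M of the 0.444 M charged, so I give the second substrate the remaining 0.150 M.

Thursday's stop gives a ratio of 4.42 and Wednesday's, from a different loading, gives 4.80. Their mean, 4.61, I call the split: the logarithm of the fraction of starting material left over the logarithm of the fraction of second substrate left. This is a selectivity factor, and I assume it holds while both steps have the same order in partner and catalyst.

What does winter leave? The fraction of starting material left must equal the fraction of second substrate left raised to the split, with the two takings adding up to [partner]. Starting from Thursday's stop and averaging each trial with what it returns, I get 27.9%, then 28.1%.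

Does the target survive? Thursday's readings, taken with the starting material flat, show it falling at 0.394 h⁻¹, so 12 h leaves 0.884% of it. I therefore expect over-reaction product to lead at 71.9%, more than the starting material. In summer the catalyst cancels from the split under my assumption, so I expect the same figure, though no run tests this.

The forecast also has over-reaction product leading, but at 86% (78% to 91%) in winter and 95% (86% to 99%) in summer; of the step from winter to summer it says: “Doubling catalyst should roughly double the integrated conversion”. My winter figure is lower than the forecast's.

The flask gives 71.8% of over-reaction product in winter and 71.8% of over-reaction product in summer. At 12.0 h, partner stands at 0% of its charge in winter and 0% in summer, with 28.0% and 28.0% of the starting material left.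

    starting material + partner + catalyst → catalyst + target (k = 7.55 M⁻² s⁻¹)
    second substrate + partner + catalyst → catalyst + second product (k = 1.63 M⁻² s⁻¹)
    target → over-reaction product (k = 1.36 × 10⁻⁴ s⁻¹)

The split serves again for the neighbour of winter charged with 0.15 M of starting material: two rounds of the same balance from Wednesday's stop give 8.50% left, and that neighbour ends with 8.4% starting material and 91.3% over-reaction product.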